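Readings and results come from a simulation with constants of no real substance; noise was put on by code.

Read the clock first.

- grey: starting material 7.5 mM; partner 4.75 mM; run made earlier
- flask: starting material 5.0 mM; partner 4.75 mM; time 3.0 min

grey run (percent of the starting material charged)

| time / s | product / % | open intermediate / % |
|---|---|---|
| 10.0 | 7.6 | 12.9 |
| 15.0 | 14.1 | 14.7 |
| 30.0 | 30.4 | 20.4 |
| 50.0 | 41.6 | 26.8 |

(each reading ± 0.5 percentage points)

1. amount of product in the flask at 3.0 min, in percent of the starting material charged
2. amount of open intermediate in the flask at 3.0 min, in percent of the starting material charged



In the grey run, product plus open intermediate is what has left the starting material. At 50.0 s that sum is 68.4%, which gives a first-order constant of 0.0230 s⁻¹. The reading at 10.0 s gives 0.0229 s⁻¹, so you can freeze it. A first-order clock counts in shares of the charge, so by 3.0 min your flask and a grey charge have each released 98.4%.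

The two differ in starting material and hold the same partner. Each holds 4.75 mM, the limiting reagent in both, but that is 63.3% of the grey charge and 95.0% of the flask's. If each product takes one partner, whatever is released beyond the partner must stay open. So call the released share minus the ratio of partner to starting material the floor of open intermediate: 3.42% for the flask, and 35.1% for the grey charge at that time. The grey floor stands higher because its partner covers a smaller share. I commit to that bound for the flask: on the same one-to-one count, any open intermediate above the floor stands for partner that has not become product.

The forecast goes further, with 67% product and 31% open intermediate, and it says: “I lean towards reversibility, with a wide range”.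

The flask gives 70.4% product and 28.0% open intermediate at 3.0 min.

    starting material → open intermediate (k = 0.0230 s⁻¹)
    open intermediate + second intermediate → product (k = 170 L mol⁻¹ s⁻¹)
    second intermediate → decomposed reagent (k = 0.0400 s⁻¹)
    partner → second intermediate (k = 0.0340 s⁻¹)

At that time the flask holds 0.22% of its partner and 1.22 mM of decomposed reagent. Its open intermediate stands 25 percentage points above the floor, which is 1.23 mM of the charge, close to that decomposed reagent. With 20 mM of starting material, the same flask has a floor of 74.7% and holds 76.0% open intermediate.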